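The carbocycle is disconnected across C6–C7 and C8–C8a into a 4-(acylmethylene)-4H-pyran and (R)-lactic acid. The target's 4-alkylidene-4H-pyran (ring O2, C1, C3, C4, C4a, C8a) is an ambiphile: the exocyclic acyl carbon C6 is electrophilic, the enol-ether carbon C8a nucleophilic. In one operation the silyl ketene acetal of the lactic acid pivalaldehyde acetal is C-acylated at C7 by the pyranylidene acylium, and its own carbonyl C8 then acylates C8a. This closes ring C4a–C5–C6–C7–C8–C8a and sets C7 from the acetal stereocentre. The precursor is a monocyclic pyranylidene acid chloride carrying a phosphonium handle for the later Wittig coupling; C8 is reduced last.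

Key step: step 10

Assumption: atom labels follow the isochromene numbering of the target (O2, C1, C3, C4, C4a, C5–C8, C8a); compounds 1, 10, 11 and 16 are taken as purchasable; the exocyclic pyranylidene C=C bond of 6–9 and 14 is an interconverting E/Z pair (push-pull alkene), so no geometry is assigned to it.

Step 1
Reactants: 1 comanic acid (4-oxo-4H-pyran-2-carboxylic acid)
Product: 2 2-(hydroxymethyl)-4H-pyran-4-one
Conditions: i-BuOCOCl, N-methylmorpholine, THF, −15 °C; then NaBH4, H2O, 0 °C
Reagents that add atoms: none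
Why: Mixed carbonic anhydride activation followed by borohydride reduction converts the acid into the primary alcohol, while the vinylogous-ester carbonyl of the pyranone is too electron-rich to be reduced at low temperature.

Step 2
Reactants: 2 2-(hydroxymethyl)-4H-pyran-4-one
Product: 3 2-(chloromethyl)-4H-pyran-4-one
Conditions: SOCl2, CH2Cl2, 0 °C → rt
Reagents that add atoms: thionyl chloride, O=S(Cl)Cl
Why: Chlorodehydroxylation through the chlorosulfite, as is usual for 2-(hydroxymethyl)-4-pyranones, gives the primary chloride.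

Step 3
Reactants: 3 2-(chloromethyl)-4H-pyran-4-one
Product: 4 2-(chloromethyl)-4H-pyran-4-thione
Conditions: Lawesson's reagent (0.55 equiv), toluene, 80 °C
Reagents that add atoms: Lawesson's reagent, COc1ccc(cc1)P1(=S)SP(=S)(S1)c1ccc(OC)cc1
Why: Thionation exchanges the polarised vinylogous-ester C=O for C=S through a thiaoxaphosphetane and leaves the alkyl chloride untouched.

Step 4
Reactants: 4 2-(chloromethyl)-4H-pyran-4-thione
Product: 6 tert-butyl 2-[2-(chloromethyl)-4H-pyran-4-ylidene]acetate, via spiro thiirane 5 (not isolated)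
Conditions: tert-butyl diazoacetate, Rh2(OAc)4 (1 mol%), toluene, 60 °C; then PPh3 (1.05 equiv), rt
Reagents that add atoms: tert-butyl diazoacetate, [N-]=[N+]=CC(=O)OC(C)(C)C
Why: Barton–Kellogg olefination: the rhodium carbenoid adds to sulfur, the thiocarbonyl ylide closes to thiirane 5, and PPh3 extrudes sulfur to give the push-pull alkene.

Step 5
Reactants: 6 tert-butyl 2-[2-(chloromethyl)-4H-pyran-4-ylidene]acetate
Product: 7 tert-butyl 2-chloro-2-[2-(chloromethyl)-4H-pyran-4-ylidene]acetate
Conditions: N-chlorosuccinimide, CH2Cl2, 0 °C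
Reagents that add atoms: N-chlorosuccinimide, O=C1CCC(=O)N1Cl
Why: Electrophilic chlorination at the exocyclic α-carbon, the most nucleophilic site of the dienol-ether/ester push-pull system, followed by loss of the proton restores the pyranylidene and installs the C5 chlorine.

Step 6
Reactants: 7 tert-butyl 2-chloro-2-[2-(chloromethyl)-4H-pyran-4-ylidene]acetate
Product: 8 tributyl{[4-(2-tert-butoxy-1-chloro-2-oxoethylidene)-4H-pyran-2-yl]methyl}phosphonium chloride
Conditions: PBu3, MeCN, rt → 40 °C
Reagents that add atoms: tributylphosphine, CCCCP(CCCC)CCCC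
Why: SN2 quaternisation of the primary, allylic-type chloride by the trialkylphosphine installs the Wittig handle, which later also shields C4.

Step 7
Reactants: 8 tributyl{[4-(2-tert-butoxy-1-chloro-2-oxoethylidene)-4H-pyran-2-yl]methyl}phosphonium chloride
Product: 9 tributyl{[4-(1,2-dichloro-2-oxoethylidene)-4H-pyran-2-yl]methyl}phosphonium chloride
Conditions: SOCl2 (neat, trace H2O), rt; evaporate, use crude
Reagents that add atoms: thionyl chloride, O=S(Cl)Cl
Why: Direct conversion of a tert-butyl ester into the acid chloride with thionyl chloride (acidolysis of the tert-butyl group, then chlorination); the phosphonium salt is inert.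

Step 8
Reactants: 10 (R)-lactic acid, 11 pivalaldehyde
Product: 12 (2R,5R)-2-tert-butyl-5-methyl-1,3-dioxolan-4-one
Conditions: p-TsOH·H2O (cat.), H2SO4 (cat.), pentane, reflux, Dean–Stark; recrystallisation
Reagents that add atoms: none
Why: Acid-catalysed acetalisation with removal of water gives the cis-2,5-disubstituted dioxolanone (thermodynamic and crystallisation control), which stores the chirality of lactic acid at the new acetal carbon.

Step 9
Reactants: 12 (2R,5R)-2-tert-butyl-5-methyl-1,3-dioxolan-4-one
Product: 13 (2R)-2-tert-butyl-4-[(tert-butyldimethylsilyl)oxy]-5-methyl-1,3-dioxole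
Conditions: LiN(i-Pr)2, THF, −78 °C; then t-BuMe2SiCl, −78 °C → rt; use crude
Reagents that add atoms: tert-butyldimethylsilyl chloride, CC(C)(C)[Si](C)(C)Cl
Why: Kinetic enolisation and O-silylation give the silyl ketene acetal; the lactic acid stereocentre becomes trigonal while the acetal stereocentre persists (self-regeneration of stereocentres).

Step 10
Reactants: 9 tributyl{[4-(1,2-dichloro-2-oxoethylidene)-4H-pyran-2-yl]methyl}phosphonium chloride, 13 (2R)-2-tert-butyl-4-[(tert-butyldimethylsilyl)oxy]-5-methyl-1,3-dioxole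
Product: 15 tributyl{[(7R)-5-chloro-7-hydroxy-7-methyl-6,8-dioxo-7,8-dihydro-6H-isochromen-3-yl]methyl}phosphonium trifluoromethanesulfonate, via C-acylated dioxolanone 14 (not isolated)
Conditions: AgOSO2CF3 (2.1 equiv), 2,6-di-tert-butyl-4-methylpyridine (1.2 equiv), CH2Cl2, −78 °C → 0 °C; then aq. NaHCO3
Reagents that add atoms: silver trifluoromethanesulfonate, [Ag+].[O-]S(=O)(=O)C(F)(F)F
Why: Proposed new method: AgOSO2CF3 ionises 9 to a pyrylium-stabilised acylium (ketene-like at C6); silyl ketene acetal 13 attacks C6 through its methyl-bearing carbon on the face anti to the tert-butyl group (self-regeneration of stereocentres; C7 is the only new stereocentre and should end R), and the silyl triflate released activates the dioxolanone carbonyl C8 of 14, which acylates the enol-ether carbon C8a (β to O2) before aqueous work-up collapses the silylated hemiketal with loss of pivalaldehyde. The closest known reaction types are the Lewis-acid-mediated C-acylation of silyl ketene acetals by acyl halides (Mukaiyama type) and the intramolecular Friedel–Crafts acylation of enol ethers and vinylogous esters; their union as a formal [4+2] double acylation is new. The six-membered ring closes in a 6-(enolexo)-exo-trig mode. Site selectivity (C8a, not C4) should be secured by the cationic, bulky tributylphosphoniomethyl group next to C4, and C- over O-acylation by the soft acylium and transfer of silicon to triflate. Both E and Z isomers about C4a=C5 should converge because the push-pull bond rotates before closure.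

Step 11
Reactants: 16 (S)-α-methyl-γ-butyrolactone ((3S)-3-methyloxolan-2-one)
Product: 17 (3S)-3-methyloxolan-2-ol (lactol, anomeric mixture)
Conditions: i-Bu2AlH (1.05 equiv), CH2Cl2, −78 °C; Rochelle salt work-up
Reagents that add atoms: none
Why: Partial reduction of the lactone stops at the tetrahedral aluminium acetal at low temperature; the α-stereocentre is not touched.

Step 12
Reactants: 17 (3S)-3-methyloxolan-2-ol
Product: 18 (2E,4S)-6-hydroxy-2,4-dimethylhex-2-enal
Conditions: Ph3P=C(CH3)CHO (1.05 equiv), toluene, 80 °C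
Reagents that add atoms: 2-(triphenylphosphoranylidene)propanal, CC(C=O)=P(c1ccccc1)(c1ccccc1)c1ccccc1
Why: Wittig reaction of the open hydroxy-aldehyde form of the lactol with a formyl-stabilised ylide should give the E-trisubstituted enal; no base is present, so the α-stereocentre should not epimerise.

Step 13
Reactants: 15 tributyl{[(7R)-5-chloro-7-hydroxy-7-methyl-6,8-dioxo-7,8-dihydro-6H-isochromen-3-yl]methyl}phosphonium trifluoromethanesulfonate, 18 (2E,4S)-6-hydroxy-2,4-dimethylhex-2-enal
Product: 19 (7R)-5-chloro-7-hydroxy-3-[(1E,3E,5S)-7-hydroxy-3,5-dimethylhepta-1,3-dien-1-yl]-7-methyl-6H-isochromene-6,8(7H)-dione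
Conditions: Et3N (1.5 equiv), CH2Cl2–toluene, rt → 50 °C
Reagents that add atoms: none
Why: Wittig olefination: the ylide from 15 is stabilised through the pyranylidene dienone, so a weak amine base suffices and the trialkylphosphonium ylide should give the new C=C bond E; the tertiary alcohol and the non-enolisable diketone should tolerate these conditions.

Step 14
Reactants: 19 (7R)-5-chloro-7-hydroxy-3-[(1E,3E,5S)-7-hydroxy-3,5-dimethylhepta-1,3-dien-1-yl]-7-methyl-6H-isochromene-6,8(7H)-dione
Product: 20 (7R,8R)-5-chloro-7,8-dihydroxy-3-[(1E,3E,5S)-7-hydroxy-3,5-dimethylhepta-1,3-dien-1-yl]-7-methyl-7,8-dihydro-6H-isochromen-6-one (target)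
Conditions: 2-methyl-CBS-oxazaborolidine (0.5 equiv, matched enantiomer), catecholborane (4 equiv), CH2Cl2–toluene, −78 °C; then MeOH, pH 7 buffer
Reagents that add atoms: none
Why: Corey–Bakshi–Shibata reduction: hydride should add 1,2 to C8, the more ketone-like carbonyl (C6 is the acceptor end of the cross-conjugated pyranylidene chromophore), from the face anti to the C7–O bond (Felkin–Anh, the C7 hydroxyl being tied up in the flask as a non-chelating catechol borate), a face the matched catalyst also selects (C7 presumably acting as the large group), which sets C8 as R and the diol cis.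

Compound list
1 | comanic acid (4-oxo-4H-pyran-2-carboxylic acid) | O=C(O)C1=CC(=O)C=CO1 | starting material
2 | 2-(hydroxymethyl)-4H-pyran-4-one | OCC1=CC(=O)C=CO1 | intermediate
3 | 2-(chloromethyl)-4H-pyran-4-one | ClCC1=CC(=O)C=CO1 | intermediate
4 | 2-(chloromethyl)-4H-pyran-4-thione | ClCC1=CC(=S)C=CO1 | intermediate
5 | tert-butyl 7-(chloromethyl)-6-oxa-1-thiaspiro[2.5]octa-4,7-diene-2-carboxylate (spiro thiirane, not isolated) | ClCC1=CC2(SC2C(=O)OC(C)(C)C)C=CO1 | intermediate
6 | tert-butyl 2-[2-(chloromethyl)-4H-pyran-4-ylidene]acetate | ClCC1=CC(=CC(=O)OC(C)(C)C)C=CO1 | intermediate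
7 | tert-butyl 2-chloro-2-[2-(chloromethyl)-4H-pyran-4-ylidene]acetate | ClCC1=CC(=C(Cl)C(=O)OC(C)(C)C)C=CO1 | intermediate
8 | tributyl{[4-(2-tert-butoxy-1-chloro-2-oxoethylidene)-4H-pyran-2-yl]methyl}phosphonium chloride | [Cl-].CCCC[P+](CCCC)(CCCC)CC1=CC(=C(Cl)C(=O)OC(C)(C)C)C=CO1 | intermediate
9 | tributyl{[4-(1,2-dichloro-2-oxoethylidene)-4H-pyran-2-yl]methyl}phosphonium chloride | [Cl-].CCCC[P+](CCCC)(CCCC)CC1=CC(=C(Cl)C(Cl)=O)C=CO1 | intermediate
10 | (R)-lactic acid | C[C@@H](O)C(=O)O | starting material
11 | pivalaldehyde | CC(C)(C)C=O | starting material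
12 | (2R,5R)-2-tert-butyl-5-methyl-1,3-dioxolan-4-one | C[C@H]1O[C@@H](C(C)(C)C)OC1=O | intermediate
13 | (2R)-2-tert-butyl-4-[(tert-butyldimethylsilyl)oxy]-5-methyl-1,3-dioxole | CC1=C(O[Si](C)(C)C(C)(C)C)O[C@H](C(C)(C)C)O1 | intermediate
14 | tributyl{[4-(1-chloro-2-oxo-2-[(2R,4S)-2-tert-butyl-4-methyl-5-oxo-1,3-dioxolan-4-yl]ethylidene)-4H-pyran-2-yl]methyl}phosphonium trifluoromethanesulfonate (not isolated) | [O-]S(=O)(=O)C(F)(F)F.CCCC[P+](CCCC)(CCCC)CC1=CC(=C(Cl)C(=O)[C@]2(C)O[C@@H](C(C)(C)C)OC2=O)C=CO1 | intermediate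
15 | tributyl{[(7R)-5-chloro-7-hydroxy-7-methyl-6,8-dioxo-7,8-dihydro-6H-isochromen-3-yl]methyl}phosphonium trifluoromethanesulfonate | [O-]S(=O)(=O)C(F)(F)F.CCCC[P+](CCCC)(CCCC)CC1=CC2=C(Cl)C(=O)[C@](C)(O)C(=O)C2=CO1 | intermediate
16 | (S)-α-methyl-γ-butyrolactone ((3S)-3-methyloxolan-2-one) | C[C@H]1CCOC1=O | starting material
17 | (3S)-3-methyloxolan-2-ol | C[C@H]1CCOC1O | intermediate
18 | (2E,4S)-6-hydroxy-2,4-dimethylhex-2-enal | CC(/C=O)=C\[C@@H](C)CCO | intermediate
19 | (7R)-5-chloro-7-hydroxy-3-[(1E,3E,5S)-7-hydroxy-3,5-dimethylhepta-1,3-dien-1-yl]-7-methyl-6H-isochromene-6,8(7H)-dione | CC(/C=C/C1=CC2=C(Cl)C(=O)[C@](C)(O)C(=O)C2=CO1)=C\[C@@H](C)CCO | intermediate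
20 | (7R,8R)-5-chloro-7,8-dihydroxy-3-[(1E,3E,5S)-7-hydroxy-3,5-dimethylhepta-1,3-dien-1-yl]-7-methyl-7,8-dihydro-6H-isochromen-6-one | CC(/C=C/C1=CC2=C(Cl)C(=O)[C@](C)(O)[C@H](O)C2=CO1)=C\[C@@H](C)CCO | target

Total step count: 14. Longest linear sequence: 10 steps (steps 1–7, 10, 13, 14).

Steps most likely to fail

Step 10 (proposed new method). The ketene acetal may be acylated on oxygen, the nucleophile may add to an α-position of the pyrylium-like cation, or the sequence may stall after the first acylation without ring closure. The fallback uses the established alkynylbenzaldehyde route to this ring system; it sets out from 18 and comes back at 19. Wittig reaction of 18 with the ylide from [3-(trimethylsilyl)prop-2-yn-1-yl]triphenylphosphonium bromide and n-BuLi should give (3S,4E,6E)-3,5-dimethyl-9-(trimethylsilyl)nona-4,6-dien-8-yn-1-ol F1, and K2CO3 in MeOH the terminal dienyne (3S,4E,6E)-3,5-dimethylnona-4,6-dien-8-yn-1-ol F2. Sonogashira coupling (Pd(PPh3)2Cl2, CuI, Et3N) with 6-bromo-2,4-dihydroxy-3-methylbenzaldehyde should give 2,4-dihydroxy-6-[(3E,5E,7S)-9-hydroxy-5,7-dimethylnona-3,5-dien-1-yn-1-yl]-3-methylbenzaldehyde F3. Oxidative dearomatisation with Cu(MeCN)4PF6, O2 and the sparteine-type diamine of the sense that delivers 7S, followed by buffered cycloisomerisation of the alkynyl quinol, should give (7S)-7-hydroxy-3-[(1E,3E,5S)-7-hydroxy-3,5-dimethylhepta-1,3-dien-1-yl]-7-methyl-6H-isochromene-6,8(7H)-dione F4. Chlorination at C5 with N-chlorosuccinimide then gives 19.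

Step 14. Hydride may be delivered to the wrong face of C8 through chelation by the C7 hydroxyl, or C6 may be reduced in competition. The fallback makes the C8 configuration irrelevant by a stereoconvergent closure; it sets out from 19 and comes back at 20. Boc2O and DMAP should give the bis(tert-butyl carbonate) of 19 at the C7 and side-chain hydroxyls F5. NaBH4 with CeCl3·7H2O reduces C8 to the C8 carbinol as either epimer F6. CF3CO2H in CH2Cl2 then ionises the C8 hydroxyl (cation stabilised by O2 through C1=C8a), the C7 carbonate captures it with loss of its tert-butyl group, and both epimers funnel into the cis-fused 7,8-cyclic carbonate of 20 F7 while the primary carbonate is cleaved. K2CO3 in MeOH releases 20.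

Step 4. The carbenoid may attack the ring enol-ether double bonds or the alkyl chloride instead of sulfur, or sulfur extrusion may be incomplete. The fallback replaces the carbenoid by an ionic sulfide contraction; it sets out from 4 and comes back at 6. S-Alkylation of 4 with tert-butyl bromoacetate should give 4-[(2-tert-butoxy-2-oxoethyl)sulfanyl]-2-(chloromethyl)pyrylium bromide F8, and Et3N with PPh3 (Eschenmoser sulfide contraction through the episulfide) gives 6.

Further compounds
F1 | step 10 | (3S,4E,6E)-3,5-dimethyl-9-(trimethylsilyl)nona-4,6-dien-8-yn-1-ol | CC(/C=C/C#C[Si](C)(C)C)=C\[C@@H](C)CCO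
F2 | step 10 | (3S,4E,6E)-3,5-dimethylnona-4,6-dien-8-yn-1-ol | CC(/C=C/C#C)=C\[C@@H](C)CCO
F3 | step 10 | 2,4-dihydroxy-6-[(3E,5E,7S)-9-hydroxy-5,7-dimethylnona-3,5-dien-1-yn-1-yl]-3-methylbenzaldehyde | CC(/C=C/C#Cc1cc(O)c(C)c(O)c1C=O)=C\[C@@H](C)CCO
F4 | step 10 | (7S)-7-hydroxy-3-[(1E,3E,5S)-7-hydroxy-3,5-dimethylhepta-1,3-dien-1-yl]-7-methyl-6H-isochromene-6,8(7H)-dione | CC(/C=C/C1=CC2=CC(=O)[C@](C)(O)C(=O)C2=CO1)=C\[C@@H](C)CCO
F5 | step 14 | bis(tert-butyl carbonate) of 19 at the C7 and side-chain hydroxyls | CC(/C=C/C1=CC2=C(Cl)C(=O)[C@](C)(OC(=O)OC(C)(C)C)C(=O)C2=CO1)=C\[C@@H](C)CCOC(=O)OC(C)(C)C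
F6 | step 14 | C8 carbinol of F5 (either epimer) | CC(/C=C/C1=CC2=C(Cl)C(=O)[C@](C)(OC(=O)OC(C)(C)C)C(O)C2=CO1)=C\[C@@H](C)CCOC(=O)OC(C)(C)C
F7 | step 14 | cis-fused 7,8-cyclic carbonate of 20 | CC(/C=C/C1=CC2=C(Cl)C(=O)[C@]3(C)OC(=O)O[C@@H]3C2=CO1)=C\[C@@H](C)CCO
F8 | step 4 | 4-[(2-tert-butoxy-2-oxoethyl)sulfanyl]-2-(chloromethyl)pyrylium bromide | [Br-].ClCc1cc(SCC(=O)OC(C)(C)C)cc[o+]1
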